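**Plan**
- Retrosynthesis: the six C–Br bonds are cut first, then the three O–CH3 bonds of a trimethyl ether, then the diaryl ether C–O bond. The bromines sit at C2, C5 and C6 of the 4-hydroxyphenoxy ring A (numbered from its hydroxyl carbon) and at C3', C4' and C6' of the hydroquinone ring B (numbered from its ether carbon).
- Forward: an Ullmann coupling joins the two benzene rings through oxygen, BBr3 frees the three hydroxyls, and one bromination operation installs all six bromines. No ring is closed anywhere in the route.
- Enabling feature: every brominated carbon lies ortho or para to an oxygen. C2 and C6 flank the ring A hydroxyl, C5 flanks the ether oxygen, and C3', C4', C6' are the only free positions of ring B, each ortho to a hydroxyl. Once C2 and C6 carry bromine, C3 and C5 of ring A are equivalent, so the sixth bromine has no regiochemical choice.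
- Stereochemistry: the target has no stereocentre, so nothing has to be set.

Key step: step 3

Assumption: the SMILES shows no stereogenic element and rotation about the two aryl–O bonds is taken as fast at room temperature, so the target is treated as a single achiral compound.

**Step 1**
Reactants: 1 4-methoxyphenol; 2 2-bromo-1,4-dimethoxybenzene
Product: 3 1,4-dimethoxy-2-(4-methoxyphenoxy)benzene
Conditions: CuI (10 mol%), N,N-dimethylglycine (30 mol%), Cs2CO3 (2 equiv), 1,4-dioxane, 100 °C, Ar
Reagents that add atoms: none
Why: Ligand-accelerated Ullmann diaryl ether synthesis, in which the caesium phenoxide of 1 displaces bromide from 2 at copper(I); amino-acid-ligated copper should couple an electron-rich ortho-alkoxy aryl bromide with an electron-rich phenol and leave the methyl ethers untouched.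

**Step 2**
Reactants: 3 1,4-dimethoxy-2-(4-methoxyphenoxy)benzene
Product: 5 2-(4-hydroxyphenoxy)benzene-1,4-diol, via tris(dibromoboryl) ether 4 (not isolated)
Conditions: BBr3 (4.5 equiv), CH2Cl2, −78 °C to rt; then degassed H2O, 0 °C, Ar
Reagents that add atoms: none
Why: BBr3 ether cleavage, in which each methoxy oxygen coordinates boron and bromide removes the methyl group by SN2 to leave the aryloxyborane 4, which water hydrolyses to the triol, while the diaryl ether, having no sp3 carbon on oxygen, should survive.

**Step 3**
Reactants: 5 2-(4-hydroxyphenoxy)benzene-1,4-diol; 6 bromine
Product: 8 2,3,5-tribromo-6-(2,3,5-tribromo-4-hydroxyphenoxy)benzene-1,4-diol, via hexabromoquinone 7 (not isolated)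
Conditions: Br2 (8 equiv), AcOH, rt; then FeBr3 (10 mol%), 60 °C; then aq. Na2S2O4, EtOAc, rt
Reagents that add atoms: bromine (6), BrBr
Why: Every C–Br bond forms by electrophilic aromatic substitution through a Wheland intermediate stabilised by an ortho or para oxygen: C3', C4' and C6' of the hydroquinone ring and C2 and C6 next to the ring A hydroxyl should react at room temperature, whereas C5, activated only by the ether oxygen, needs FeBr3 and warming. The excess bromine is expected to take the fully brominated hydroquinone ring to the quinone level (7, which consumes the seventh equivalent; any quinone formed earlier is brominated through HBr addition and re-oxidation to the same end), and dithionite returns it to the hydroquinone in the same flask. The closest known reaction type is the exhaustive bromination of phenols and hydroquinones with Br2 in acetic acid, together with iron-assisted bromination of bromophenols at positions activated only by an ether oxygen. No ring closes and no stereocentre arises. The step must stop at six bromines with C3–H of ring A intact: after C2/C6 bromination C3 and C5 are equivalent, so the sixth bromine has only one possible site, and the surviving C–H then sits between a bromine and the ether oxygen, meta to the newest bromine, on a ring carrying three bromines, which should make it far less reactive than C5 was; keeping bromine to a small excess backs this up.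

**Compound list**
1 | 4-methoxyphenol | COc1ccc(O)cc1 | starting material
2 | 2-bromo-1,4-dimethoxybenzene | COc1ccc(OC)c(Br)c1 | starting material
3 | 1,4-dimethoxy-2-(4-methoxyphenoxy)benzene | COc1ccc(Oc2cc(OC)ccc2OC)cc1 | intermediate
4 | 1,4-bis(dibromoboryloxy)-2-[4-(dibromoboryloxy)phenoxy]benzene (tris(dibromoboryl) ether of 5; formed in the flask, not isolated) | BrB(Br)Oc1ccc(Oc2cc(OB(Br)Br)ccc2OB(Br)Br)cc1 | intermediate
5 | 2-(4-hydroxyphenoxy)benzene-1,4-diol | Oc1ccc(Oc2cc(O)ccc2O)cc1 | intermediate
6 | bromine | BrBr | starting material
7 | 2,3,5-tribromo-6-(2,3,5-tribromo-4-hydroxyphenoxy)cyclohexa-2,5-diene-1,4-dione (hexabromoquinone; formed in the flask, not isolated) | O=C1C(Br)=C(Br)C(=O)C(Oc2cc(Br)c(O)c(Br)c2Br)=C1Br | intermediate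
8 | 2,3,5-tribromo-6-(2,3,5-tribromo-4-hydroxyphenoxy)benzene-1,4-diol | Oc1c(Br)cc(Oc2c(O)c(Br)c(Br)c(O)c2Br)c(Br)c1Br | target

**Step count**
Total steps: 3. Longest linear sequence: 3.

**Steps most likely to fail**

Step 3. The sixth substitution may stall, because ring A is deactivated by two bromines and, once ring B has been oxidised, by a quinonyl-oxy substituent. Forcing it invites ipso attack para to the ring A hydroxyl with loss of the ether, or a seventh substitution at C3. Fallback: the ether-flanking bromine of ring A is put in before the coupling, so that bromine later has to enter only hydroxyl-activated positions. The path sets out from 1. Ortho-monobromination with bromine 6 (1.0 equiv, CH2Cl2, 0 °C) should give 2-bromo-4-methoxyphenol F1. Chan–Lam coupling with commercial 2,5-dimethoxyphenylboronic acid (COc1ccc(OC)c(B(O)O)c1; Cu(OAc)2 20 mol%, pyridine, 4 Å sieves, CH2Cl2, O2 balloon, rt), under which the aryl bromide is inert, should give 2-(2-bromo-4-methoxyphenoxy)-1,4-dimethoxybenzene F2. BBr3 (CH2Cl2, −78 °C to rt) and then water should give, through 2-[2-bromo-4-(dibromoboryloxy)phenoxy]-1,4-bis(dibromoboryloxy)benzene F3, the triol 2-(2-bromo-4-hydroxyphenoxy)benzene-1,4-diol F4. Bromine 6 (6.5 equiv) in AcOH at rt without iron should then brominate the five remaining positions, all ortho to a free hydroxyl, and the excess takes ring B to the quinone. The path comes back to the route at 7, which dithionite reduces to 8 as in step 3.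

Step 1. Activation of the hindered, electron-rich aryl bromide at copper may be slow, so that protodebromination and oxidative loss of the phenol take over. Fallback: the aryl–O bond is made oxidatively from a boronic acid instead of from the halide. The path sets out from 1, which is coupled at room temperature with 2,5-dimethoxyphenylboronic acid under Chan–Lam conditions (Cu(OAc)2 20 mol%, pyridine, 4 Å sieves, CH2Cl2, O2 balloon), and comes back at 3. No compound outside the list is made on this path (none F0).

Step 2. The electron-rich hydroquinone may oxidise in air to quinone and quinhydrone-type material during aqueous work-up and chromatography, so that impure triol would enter the key step. Fallback: the triol is purified and stored in an acylated, oxidation-resistant form. The path sets out from 3. After BBr3 cleavage and water quench (through 4), crude 5 is not purified but acetylated (Ac2O, pyridine, cat. DMAP, CH2Cl2, rt) to 2-(4-acetoxyphenoxy)-1,4-phenylene diacetate F5, which can be chromatographed or crystallised. Transesterification with degassed HCl in MeOH (rt, Ar) then releases the triol just before use, and the path comes back at 5.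

**Further compounds**
F1 | step 3 | 2-bromo-4-methoxyphenol | COc1ccc(O)c(Br)c1
F2 | step 3 | 2-(2-bromo-4-methoxyphenoxy)-1,4-dimethoxybenzene | COc1ccc(Oc2cc(OC)ccc2OC)c(Br)c1
F3 | step 3 | 2-[2-bromo-4-(dibromoboryloxy)phenoxy]-1,4-bis(dibromoboryloxy)benzene | BrB(Br)Oc1ccc(Oc2cc(OB(Br)Br)ccc2OB(Br)Br)c(Br)c1
F4 | step 3 | 2-(2-bromo-4-hydroxyphenoxy)benzene-1,4-diol | Oc1ccc(Oc2cc(O)ccc2O)c(Br)c1
F0 | step 1 | none | none
F5 | step 2 | 2-(4-acetoxyphenoxy)-1,4-phenylene diacetate | CC(=O)Oc1ccc(Oc2cc(OC(C)=O)ccc2OC(C)=O)cc1
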